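**Strategy**

The route rests on disconnecting the C9–C10 bond of the ten-membered carbocycle (C1–C10), whose vicinal secondary C9 and tertiary C10 oxygens, together with the C14 methyl, are the retron of a ketyl–carbonyl coupling. A SmI2 pinacol cyclisation joins a C9 aldehyde to a C10 methyl ketone, closing the carbocycle and setting both carbinol centres in one operation. Its precursor is a trans-disubstituted γ-lactone (C6, C7, C11, C12) carrying a CH2CHO arm on C7 and, on C6, a Z-trisubstituted alkenyl chain (C5=C4) with a silylated 3S carbinol and the terminal methyl ketone. The lactone and the Z alkene pre-fold the chain.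

Key step: step 13

**Remarks**

- Numbering follows the germacranolide skeleton of the target: carbocycle C1–C10, lactone carbons C11 and C12 (ring oxygen on C6), exocyclic C13, C14 on C10, C15 on C4. The target is 3S,4Z,6R,7S,9S,10S. C6 reads S in lactones 18, 23, 24 and 26–30 and R from 31 onwards, without any change in geometry, because the CIP rank of C7 changes.
- Assumption: the sense of induction in step 9 is taken from the facial preference of the same Me2Zn–ProPhenol catalyst in other aldehyde alkynylations. Both ligand antipodes are commercial, so the ligand is exchanged for its mirror image should the C6 epimer form.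
- The C3 oxygen stays silylated in the cyclisation substrate because a free hydroxyl would close a five-membered hemiketal onto the C10 ketone.
- C11 in 29 and 30 may form as either epimer and is destroyed in the elimination.

**Route**

Step 1
Reactants: 1 ethyl levulinate
Product: 2 ethyl 3-(2-methyl-1,3-dioxolan-2-yl)propanoate
Conditions: HOCH2CH2OH, p-TsOH (cat.), toluene, reflux, Dean–Stark
Reagents that add atoms: ethylene glycol, OCCO
Why: Acid-catalysed ketalisation with azeotropic removal of water masks the future C10 methyl ketone as a dioxolane that tolerates every organometallic step up to the carbonyl unmasking.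

Step 2
Reactants: 2 ethyl 3-(2-methyl-1,3-dioxolan-2-yl)propanoate
Product: 3 N-methoxy-N-methyl-3-(2-methyl-1,3-dioxolan-2-yl)propanamide
Conditions: MeNH(OMe)·HCl, i-PrMgCl, THF, −20 to 0 °C
Reagents that add atoms: N,O-dimethylhydroxylamine hydrochloride, CNOC.Cl
Why: Aminolysis of the ester by the magnesium amide (Weinreb amide formation) gives an acyl donor that stops at the ketone stage in the next step.

Step 3
Reactants: 3 N-methoxy-N-methyl-3-(2-methyl-1,3-dioxolan-2-yl)propanamide; 4 ethynyltrimethylsilane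
Product: 6 5-(2-methyl-1,3-dioxolan-2-yl)-1-(trimethylsilyl)pent-1-yn-3-one, via lithium (trimethylsilyl)acetylide 5 (not isolated)
Conditions: 4, n-BuLi, THF, −78 °C; then 3, −78 to 0 °C; aq. NH4Cl
Reagents that add atoms: none
Why: Acetylide addition to a Weinreb amide gives a chelated tetrahedral adduct that collapses to the ynone only on work-up, so over-addition is avoided and C4 and C5 are introduced.

Step 4
Reactants: 6 5-(2-methyl-1,3-dioxolan-2-yl)-1-(trimethylsilyl)pent-1-yn-3-one
Product: 7 (3S)-5-(2-methyl-1,3-dioxolan-2-yl)-1-(trimethylsilyl)pent-1-yn-3-ol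
Conditions: RuCl[(S,S)-TsDPEN](p-cymene) (cat.), i-PrOH, rt
Reagents that add atoms: none
Why: Noyori–Ikariya asymmetric transfer hydrogenation of an alkynyl ketone is a reliable entry to propargylic alcohols, the (S,S)-catalyst delivering hydride to the face that gives the 3S carbinol without touching the triple bond.

Step 5
Reactants: 7 (3S)-5-(2-methyl-1,3-dioxolan-2-yl)-1-(trimethylsilyl)pent-1-yn-3-ol
Product: 8 (3S)-5-(2-methyl-1,3-dioxolan-2-yl)pent-1-yn-3-ol
Conditions: K2CO3 (cat.), MeOH, rt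
Reagents that add atoms: none
Why: Base-catalysed methanolysis of the alkynyl–silicon bond frees the terminal alkyne needed for the directed carbometalation and leaves the ketal and the carbinol untouched.

Step 6
Reactants: 8 (3S)-5-(2-methyl-1,3-dioxolan-2-yl)pent-1-yn-3-ol
Product: 10 (1Z,3S)-1-iodo-2-methyl-5-(2-methyl-1,3-dioxolan-2-yl)pent-1-en-3-ol, via alkenylmagnesium chelate 9 (not isolated)
Conditions: MeMgBr, CuI (cat.), THF, 0 °C to rt; then I2, THF, −78 to 0 °C
Reagents that add atoms: methylmagnesium bromide, C[Mg]Br; iodine, II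
Why: Copper-catalysed anti-carbomagnesiation of the propargylic alkoxide places the methyl group on C4 and magnesium on C5 inside a five-membered chelate, so that iodinolysis with retention gives the vinyl iodide with iodine cis to C3 and thereby fixes the 4Z geometry.

Step 7
Reactants: 10 (1Z,3S)-1-iodo-2-methyl-5-(2-methyl-1,3-dioxolan-2-yl)pent-1-en-3-ol
Product: 11 tert-butyl{[(1Z,3S)-1-iodo-2-methyl-5-(2-methyl-1,3-dioxolan-2-yl)pent-1-en-3-yl]oxy}dimethylsilane
Conditions: TBSCl, imidazole, DMF, rt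
Reagents that add atoms: tert-butyldimethylsilyl chloride, CC(C)(C)[Si](C)(C)Cl
Why: Standard silylation masks the allylic C3 hydroxyl, which must stay protected to the last step so that it neither quenches the vinyllithium nor closes a hemiketal on C10 later.

Step 8
Reactants: 11 tert-butyl{[(1Z,3S)-1-iodo-2-methyl-5-(2-methyl-1,3-dioxolan-2-yl)pent-1-en-3-yl]oxy}dimethylsilane
Product: 13 (2Z,4S)-4-(tert-butyldimethylsilyloxy)-3-methyl-6-(2-methyl-1,3-dioxolan-2-yl)hex-2-enal, via Z-vinyllithium 12 (not isolated)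
Conditions: t-BuLi, Et2O, −78 °C; DMF, −78 to −20 °C; aq. NH4Cl
Reagents that add atoms: N,N-dimethylformamide, CN(C)C=O
Why: Iodine–lithium exchange proceeds with retention of alkene geometry and formylation of the vinyllithium gives the Z-enal whose aldehyde carbon is C6, the exchange being run cold in ether to suppress 1,4-migration of silicon from oxygen to carbon.

Step 9
Reactants: 13 (2Z,4S)-4-(tert-butyldimethylsilyloxy)-3-methyl-6-(2-methyl-1,3-dioxolan-2-yl)hex-2-enal; 14 methyl propiolate
Product: 16 methyl (4R,5Z,7S)-7-(tert-butyldimethylsilyloxy)-4-hydroxy-6-methyl-9-(2-methyl-1,3-dioxolan-2-yl)non-5-en-2-ynoate, via methylzinc alkynylide 15 (not isolated)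
Conditions: 14, Me2Zn, (S,S)-ProPhenol (cat.), Ph3PO (cat.), toluene, 0 °C; then 13, 0 to 4 °C; aq. NH4Cl
Reagents that add atoms: none
Why: Zinc–ProPhenol-catalysed enantioselective alkynylation of an α,β-unsaturated aldehyde forms the C6–C7 bond and sets the 6R carbinol by reagent control through Si-face delivery of the alkynyl group, the remote C3 centre having little influence.

Step 10
Reactants: 16 methyl (4R,5Z,7S)-7-(tert-butyldimethylsilyloxy)-4-hydroxy-6-methyl-9-(2-methyl-1,3-dioxolan-2-yl)non-5-en-2-ynoate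
Product: 18 (5S)-5-[(1Z,3S)-3-(tert-butyldimethylsilyloxy)-2-methyl-5-(2-methyl-1,3-dioxolan-2-yl)pent-1-en-1-yl]furan-2(5H)-one, via Z-hydroxy enoate 17 (not isolated)
Conditions: H2 (1 atm), Pd/CaCO3–Pb(OAc)2, quinoline, EtOAc, rt; then PPTS (cat.), CH2Cl2, rt
Reagents that add atoms: none
Why: Lindlar semihydrogenation of the ynoate gives the Z-enoate, whose γ-hydroxyl sits next to the ester and lactonises to the butenolide, while the hindered trisubstituted C4=C5 alkene is inert to the poisoned catalyst.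

Step 11
Reactants: 18 (5S)-5-[(1Z,3S)-3-(tert-butyldimethylsilyloxy)-2-methyl-5-(2-methyl-1,3-dioxolan-2-yl)pent-1-en-1-yl]furan-2(5H)-one; 19 (Z)-1-bromo-2-ethoxyethene
Product: 23 (4R,5S)-4-[(Z)-2-ethoxyvinyl]-5-[(1Z,3S)-3-(tert-butyldimethylsilyloxy)-2-methyl-5-(2-methyl-1,3-dioxolan-2-yl)pent-1-en-1-yl]dihydrofuran-2(3H)-one, via ethoxyvinyllithium 20 (not isolated), via lithium dialkenylcuprate 21 (not isolated), via silyl ketene acetal 22 (not isolated)
Conditions: 19, t-BuLi, Et2O, −78 °C; CuI, −40 °C; Me3SiCl, then 18, −78 °C; aq. NH4Cl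
Reagents that add atoms: none
Why: Silyl-chloride-accelerated conjugate addition of an alkenyl cuprate to a γ-substituted butenolide occurs anti to the C6 alkenyl group, which sets C7 with the trans-lactone relationship and brings in C8–C9 as a masked acetaldehyde unit.

Step 12
Reactants: 23 (4R,5S)-4-[(Z)-2-ethoxyvinyl]-5-[(1Z,3S)-3-(tert-butyldimethylsilyloxy)-2-methyl-5-(2-methyl-1,3-dioxolan-2-yl)pent-1-en-1-yl]dihydrofuran-2(3H)-one
Product: 24 2-[(2S,3S)-2-[(1Z,3S)-3-(tert-butyldimethylsilyloxy)-2-methyl-6-oxohept-1-en-1-yl]-5-oxooxolan-3-yl]acetaldehyde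
Conditions: PPTS, acetone–H2O, 40 °C
Reagents that add atoms: water, O
Why: Mild acid hydrolysis cleaves the enol ether to the C9 aldehyde and the dioxolane to the C10 methyl ketone in one operation under conditions that a secondary silyl ether and the lactone survive.

Step 13
Reactants: 24 2-[(2S,3S)-2-[(1Z,3S)-3-(tert-butyldimethylsilyloxy)-2-methyl-6-oxohept-1-en-1-yl]-5-oxooxolan-3-yl]acetaldehyde
Product: 26 (3S,4Z,6S,7S,9S,10S)-3-(tert-butyldimethylsilyloxy)-9,10-dihydroxy-13-norgermacr-4-en-12,6-olide, via samarium diolate 25 (not isolated)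
Conditions: SmI2 (0.1 M in THF, 3 equiv), THF, slow addition of 24 by syringe pump (final 2 mM), rt; then aq. NH4Cl
Reagents that add atoms: none
Why: Divalent samarium transfers one electron to the aldehyde, the more easily reduced carbonyl, and the C9 ketyl, held on trivalent samarium that also binds the C10 ketone oxygen, adds to C10, after which a second electron transfer gives the samarium diolate 25 that is protonated on work-up. The closest known reaction type is the intramolecular SmI2 pinacol coupling of keto-aldehydes, routine for five- to eight-membered rings and here stretched to ten. The carbocycle C1–C10 closes head to tail by a 10-exo-trig attack of the ketyl carbon on the ketone, the trans-fused lactone at C6–C7 and the Z C4=C5 alkene removing rotors and turning the two chain ends towards each other. C9 and C10 are set together: the samarium bridge keeps the two oxygens synclinal while the ring bonds C8–C9 and C10–C1 lie anti, which should give the threo (9S,10S) diol, and the ketone face that is attacked is chosen by the ring conformation that C6, C7 and the pseudo-equatorial C3 silyloxy group impose. The step needs carbonyl–carbonyl coupling to win over ketyl–alkene cyclisation, lactone reduction and intermolecular coupling, which is secured by the trans-lactone (closure of C9 onto C5 would demand a trans-fused bicyclo[3.3.0]octane), by leaving out HMPA and proton donors, and by slow addition at high dilution.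

Step 14
Reactants: 26 (3S,4Z,6S,7S,9S,10S)-3-(tert-butyldimethylsilyloxy)-9,10-dihydroxy-13-norgermacr-4-en-12,6-olide
Product: 27 9,10-bis(trimethylsilyl) ether of 26
Conditions: Me3SiOTf, 2,6-lutidine, CH2Cl2, −78 to 0 °C
Reagents that add atoms: trimethylsilyl trifluoromethanesulfonate, C[Si](C)(C)OS(=O)(=O)C(F)(F)F
Why: Transient silylation of the secondary C9 and tertiary C10 hydroxyls removes the acidic protons and prevents a C9 alkoxide from attacking the lactone carbonyl during the enolate chemistry that follows.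

Step 15
Reactants: 27 9,10-bis(trimethylsilyl) ether of 26
Product: 32 (3S,4Z,6R,7S,9S,10S)-3-(tert-butyldimethylsilyloxy)-9,10-dihydroxygermacra-4,11(13)-dien-12,6-olide, via lithium enolate 28 (not isolated), via Mannich base 29 (not isolated), via ammonium iodide 30 (not isolated), via bis-silyl methylene lactone 31 (not isolated)
Conditions: LiN(i-Pr)2, THF, −78 °C; CH2=NMe2+ I−, −78 °C to rt; MeI, MeOH, rt; NaHCO3, CH2Cl2–H2O; then citric acid, MeOH, 0 °C
Reagents that add atoms: N,N-dimethylmethyleneiminium iodide (Eschenmoser's salt), C=[N+](C)C.[I-]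
Why: α-Methylenation of the lactone by the Mannich route (enolate aminomethylation, quaternisation and β-elimination of trimethylamine) installs C13 as the exocyclic methylene, and the closing mild acidic methanolysis strips only the labile trimethylsilyl ethers and leaves the C3 tert-butyldimethylsilyl ether.

Step 16
Reactants: 32 (3S,4Z,6R,7S,9S,10S)-3-(tert-butyldimethylsilyloxy)-9,10-dihydroxygermacra-4,11(13)-dien-12,6-olide; 33 angelic acid
Product: 35 (3S,4Z,6R,7S,9S,10S)-9-angeloyloxy-3-(tert-butyldimethylsilyloxy)-10-hydroxygermacra-4,11(13)-dien-12,6-olide, via mixed anhydride 34 (not isolated)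
Conditions: 33, 2,4,6-Cl3C6H2COCl, Et3N, toluene, rt; then 32, toluene, 80 °C
Reagents that add atoms: none
Why: Yamaguchi-type esterification through the mixed anhydride of angelic acid, run without a nucleophilic catalyst so that the Z acyl group does not isomerise to the tiglate, acylates the secondary C9 hydroxyl because the tertiary C10 hydroxyl is too hindered to react.

Step 17
Reactants: 35 (3S,4Z,6R,7S,9S,10S)-9-angeloyloxy-3-(tert-butyldimethylsilyloxy)-10-hydroxygermacra-4,11(13)-dien-12,6-olide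
Product: 36 (3S,4Z,6R,7S,9S,10S)-9-angeloyloxy-3,10-dihydroxygermacra-4,11(13)-dien-12,6-olide (target)
Conditions: HF·pyridine, pyridine, THF, 0 °C to rt
Reagents that add atoms: none
Why: Buffered fluoride desilylation removes the C3 silyl ether under conditions that leave the α-methylene lactone, the angelate and the tertiary alcohol intact and so gives the target.

**Compound list**

1 | ethyl levulinate (ethyl 4-oxopentanoate) | CCOC(=O)CCC(C)=O | starting material
2 | ethyl 3-(2-methyl-1,3-dioxolan-2-yl)propanoate | CCOC(=O)CCC1(C)OCCO1 | intermediate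
3 | N-methoxy-N-methyl-3-(2-methyl-1,3-dioxolan-2-yl)propanamide | CON(C)C(=O)CCC1(C)OCCO1 | intermediate
4 | ethynyltrimethylsilane | C#C[Si](C)(C)C | starting material
5 | lithium (trimethylsilyl)acetylide | [Li]C#C[Si](C)(C)C | intermediate (not isolated)
6 | 5-(2-methyl-1,3-dioxolan-2-yl)-1-(trimethylsilyl)pent-1-yn-3-one | C[Si](C)(C)C#CC(=O)CCC1(C)OCCO1 | intermediate
7 | (3S)-5-(2-methyl-1,3-dioxolan-2-yl)-1-(trimethylsilyl)pent-1-yn-3-ol | C[Si](C)(C)C#C[C@@H](O)CCC1(C)OCCO1 | intermediate
8 | (3S)-5-(2-methyl-1,3-dioxolan-2-yl)pent-1-yn-3-ol | C#C[C@@H](O)CCC1(C)OCCO1 | intermediate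
9 | (5S)-4-methyl-5-[2-(2-methyl-1,3-dioxolan-2-yl)ethyl]-2,5-dihydro-1,2-oxamagnesole (alkenylmagnesium alkoxide chelate, Mg on C5 cis to the C3 oxygen) | CC1=C[Mg]O[C@H]1CCC2(C)OCCO2 | intermediate (not isolated)
10 | (1Z,3S)-1-iodo-2-methyl-5-(2-methyl-1,3-dioxolan-2-yl)pent-1-en-3-ol | I/C=C(/C)[C@@H](O)CCC1(C)OCCO1 | intermediate
11 | tert-butyl{[(1Z,3S)-1-iodo-2-methyl-5-(2-methyl-1,3-dioxolan-2-yl)pent-1-en-3-yl]oxy}dimethylsilane | I/C=C(/C)[C@@H](O[Si](C)(C)C(C)(C)C)CCC1(C)OCCO1 | intermediate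
12 | [(1Z,3S)-3-(tert-butyldimethylsilyloxy)-2-methyl-5-(2-methyl-1,3-dioxolan-2-yl)pent-1-en-1-yl]lithium | [Li]/C=C(/C)[C@@H](O[Si](C)(C)C(C)(C)C)CCC1(C)OCCO1 | intermediate (not isolated)
13 | (2Z,4S)-4-(tert-butyldimethylsilyloxy)-3-methyl-6-(2-methyl-1,3-dioxolan-2-yl)hex-2-enal | O=C/C=C(/C)[C@@H](O[Si](C)(C)C(C)(C)C)CCC1(C)OCCO1 | intermediate
14 | methyl propiolate | C#CC(=O)OC | starting material
15 | methyl 3-(methylzincio)propiolate | C[Zn]C#CC(=O)OC | intermediate (not isolated)
16 | methyl (4R,5Z,7S)-7-(tert-butyldimethylsilyloxy)-4-hydroxy-6-methyl-9-(2-methyl-1,3-dioxolan-2-yl)non-5-en-2-ynoate | COC(=O)C#C[C@H](O)/C=C(/C)[C@@H](O[Si](C)(C)C(C)(C)C)CCC1(C)OCCO1 | intermediate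
17 | methyl (2Z,4S,5Z,7S)-7-(tert-butyldimethylsilyloxy)-4-hydroxy-6-methyl-9-(2-methyl-1,3-dioxolan-2-yl)nona-2,5-dienoate | COC(=O)/C=C\[C@H](O)/C=C(/C)[C@@H](O[Si](C)(C)C(C)(C)C)CCC1(C)OCCO1 | intermediate (not isolated)
18 | (5S)-5-[(1Z,3S)-3-(tert-butyldimethylsilyloxy)-2-methyl-5-(2-methyl-1,3-dioxolan-2-yl)pent-1-en-1-yl]furan-2(5H)-one | O=C1C=C[C@@H](/C=C(/C)[C@@H](O[Si](C)(C)C(C)(C)C)CCC2(C)OCCO2)O1 | intermediate
19 | (Z)-1-bromo-2-ethoxyethene | CCO/C=C\Br | starting material
20 | (Z)-2-ethoxyvinyllithium | CCO/C=C\[Li] | intermediate (not isolated)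
21 | lithium bis[(Z)-2-ethoxyvinyl]cuprate | CCO/C=C\[Cu-]/C=C\OCC.[Li+] | intermediate (not isolated)
22 | trimethylsilyl ketene acetal of 23 (2-trimethylsilyloxy-4,5-dihydrofuran, trans at C6/C7) | C[Si](C)(C)OC1=C[C@H](/C=C\OCC)[C@@H](/C=C(/C)[C@@H](O[Si](C)(C)C(C)(C)C)CCC2(C)OCCO2)O1 | intermediate (not isolated)
23 | (4R,5S)-4-[(Z)-2-ethoxyvinyl]-5-[(1Z,3S)-3-(tert-butyldimethylsilyloxy)-2-methyl-5-(2-methyl-1,3-dioxolan-2-yl)pent-1-en-1-yl]dihydrofuran-2(3H)-one (trans-lactone) | O=C1C[C@H](/C=C\OCC)[C@@H](/C=C(/C)[C@@H](O[Si](C)(C)C(C)(C)C)CCC2(C)OCCO2)O1 | intermediate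
24 | 2-[(2S,3S)-2-[(1Z,3S)-3-(tert-butyldimethylsilyloxy)-2-methyl-6-oxohept-1-en-1-yl]-5-oxooxolan-3-yl]acetaldehyde (trans-lactone keto-aldehyde, precursor of the key step) | O=C1C[C@H](CC=O)[C@@H](/C=C(/C)[C@@H](O[Si](C)(C)C(C)(C)C)CCC(C)=O)O1 | intermediate
25 | iodosamarium 9,10-diolate of 26 (trivalent samarium bridging O9 and O10) | C1C(=O)O[C@@H]2/C=C(/C)[C@@H](O[Si](C)(C)C(C)(C)C)CC[C@]3(C)O[Sm](I)O[C@H]3C[C@@H]12 | intermediate (not isolated)
26 | (3S,4Z,6S,7S,9S,10S)-3-(tert-butyldimethylsilyloxy)-9,10-dihydroxy-13-norgermacr-4-en-12,6-olide (macrocyclic diol lactone, product of the key step) | C1C(=O)O[C@@H]2/C=C(/C)[C@@H](O[Si](C)(C)C(C)(C)C)CC[C@](C)(O)[C@@H](O)C[C@@H]12 | intermediate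
27 | 9,10-bis(trimethylsilyl) ether of 26 | C1C(=O)O[C@@H]2/C=C(/C)[C@@H](O[Si](C)(C)C(C)(C)C)CC[C@](C)(O[Si](C)(C)C)[C@@H](O[Si](C)(C)C)C[C@@H]12 | intermediate
28 | lithium enolate of 27 (C11=C12–OLi) | C1=C(O[Li])O[C@@H]2/C=C(/C)[C@@H](O[Si](C)(C)C(C)(C)C)CC[C@](C)(O[Si](C)(C)C)[C@@H](O[Si](C)(C)C)C[C@@H]12 | intermediate (not isolated)
29 | 11-[(dimethylamino)methyl] derivative of 27 (Mannich base, C11 configuration immaterial) | CN(C)CC1C(=O)O[C@@H]2/C=C(/C)[C@@H](O[Si](C)(C)C(C)(C)C)CC[C@](C)(O[Si](C)(C)C)[C@@H](O[Si](C)(C)C)C[C@@H]12 | intermediate (not isolated)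
30 | trimethylammonium iodide derived from 29 | C[N+](C)(C)CC1C(=O)O[C@@H]2/C=C(/C)[C@@H](O[Si](C)(C)C(C)(C)C)CC[C@](C)(O[Si](C)(C)C)[C@@H](O[Si](C)(C)C)C[C@@H]12.[I-] | intermediate (not isolated)
31 | (3S,4Z,6R,7S,9S,10S)-3-(tert-butyldimethylsilyloxy)-9,10-bis(trimethylsilyloxy)germacra-4,11(13)-dien-12,6-olide | C=C1C(=O)O[C@@H]2/C=C(/C)[C@@H](O[Si](C)(C)C(C)(C)C)CC[C@](C)(O[Si](C)(C)C)[C@@H](O[Si](C)(C)C)C[C@@H]12 | intermediate (not isolated)
32 | (3S,4Z,6R,7S,9S,10S)-3-(tert-butyldimethylsilyloxy)-9,10-dihydroxygermacra-4,11(13)-dien-12,6-olide | C=C1C(=O)O[C@@H]2/C=C(/C)[C@@H](O[Si](C)(C)C(C)(C)C)CC[C@](C)(O)[C@@H](O)C[C@@H]12 | intermediate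
33 | angelic acid ((Z)-2-methylbut-2-enoic acid) | C/C=C(/C)C(=O)O | starting material
34 | angelic 2,4,6-trichlorobenzoic anhydride | C/C=C(/C)C(=O)OC(=O)c1c(Cl)cc(Cl)cc1Cl | intermediate (not isolated)
35 | (3S,4Z,6R,7S,9S,10S)-9-angeloyloxy-3-(tert-butyldimethylsilyloxy)-10-hydroxygermacra-4,11(13)-dien-12,6-olide | C=C1C(=O)O[C@@H]2/C=C(/C)[C@@H](O[Si](C)(C)C(C)(C)C)CC[C@](C)(O)[C@@H](OC(=O)/C(C)=C\C)C[C@@H]12 | intermediate
36 | (3S,4Z,6R,7S,9S,10S)-9-angeloyloxy-3,10-dihydroxygermacra-4,11(13)-dien-12,6-olide | C=C1C(=O)O[C@@H]2/C=C(/C)[C@@H](O)CC[C@](C)(O)[C@@H](OC(=O)/C(C)=C\C)C[C@@H]12 | target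

**Step count and risk**

Total step count: 17. Longest linear sequence: 17 steps (from ethyl levulinate; compounds 4, 14, 19 and 33 enter as purchased materials).

Steps most likely to fail:

1. Step 13. The ketyl may add with the wrong facial sense at C9, so that the C9 hydroxyl comes out epimeric or as a mixture. The fallback sets out from 24 and comes back at 26. The coupling is run as in step 13 and the C9-epimeric diol F1 is carried on. Dess–Martin oxidation of its secondary hydroxyl gives the 9-oxo-10-hydroxy lactone F2, in which C10 is untouched. Reduction with the bulky, non-chelating hydride K[HB(s-Bu)3] (THF, −78 °C) should then attack anti to the C10 oxygen from the ring periphery (polar Felkin–Anh) and return 26. A mixture of C9 epimers converges on F2 in the same way. C10 cannot be repaired by this means.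

2. Step 9. The hindered Z-enal may isomerise to the E-enal under the basic zinc alkoxide conditions, or alkynyl transfer may show poor face selectivity. The fallback sets out from 11 and comes back at 18. Vinyllithium 12, generated as in step 8, is added to the Weinreb amide methyl 4-[methoxy(methyl)amino]-4-oxobutanoate F3 (from methyl 4-chloro-4-oxobutanoate and N,O-dimethylhydroxylamine) to give the Z-enone keto ester F4. Corey–Bakshi–Shibata reduction with the (R)-2-methyl-oxazaborolidine and catecholborane, the alkenyl group acting as the large substituent, gives the hydroxy ester F5. This lactonises (PPTS) to the γ-alkenyl butanolide F6. α-Selenenylation (LiN(i-Pr)2, PhSeBr, −78 °C) gives the α-phenylselanyl lactone F7, and oxidative syn-elimination (H2O2, pyridine, 0 °C) returns butenolide 18.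

3. Step 11. Transfer of the β-alkoxyvinyl ligand from copper may be inefficient, or excess stoichiometric cuprate may open the allylic lactone at C6 in an SN2′ sense. The fallback sets out from 18 and comes back at 24. Copper-catalysed conjugate addition of vinylmagnesium bromide (CuBr·SMe2 cat., Me3SiCl, THF, −78 °C) gives the trans 7-vinyl lactone F8. Hydroboration of the monosubstituted alkene with 9-BBN and oxidation with NaBO3·4H2O gives the primary alcohol F9. Dess–Martin oxidation gives the aldehyde F10, and PPTS in wet acetone removes the dioxolane to give 24.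

**Further compounds**

F1 | step 13 | C9 epimer of 26, (3S,4Z,6S,7S,9R,10S)-3-(tert-butyldimethylsilyloxy)-9,10-dihydroxy-13-norgermacr-4-en-12,6-olide | C1C(=O)O[C@@H]2/C=C(/C)[C@@H](O[Si](C)(C)C(C)(C)C)CC[C@](C)(O)[C@H](O)C[C@@H]12
F2 | step 13 | (3S,4Z,6S,7S,10S)-3-(tert-butyldimethylsilyloxy)-10-hydroxy-9-oxo-13-norgermacr-4-en-12,6-olide | C1C(=O)O[C@@H]2/C=C(/C)[C@@H](O[Si](C)(C)C(C)(C)C)CC[C@](C)(O)C(=O)C[C@@H]12
F3 | step 9 | methyl 4-[methoxy(methyl)amino]-4-oxobutanoate | COC(=O)CCC(=O)N(C)OC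
F4 | step 9 | methyl (5Z,7S)-7-(tert-butyldimethylsilyloxy)-6-methyl-9-(2-methyl-1,3-dioxolan-2-yl)-4-oxonon-5-enoate | COC(=O)CCC(=O)/C=C(/C)[C@@H](O[Si](C)(C)C(C)(C)C)CCC1(C)OCCO1
F5 | step 9 | methyl (4S,5Z,7S)-7-(tert-butyldimethylsilyloxy)-4-hydroxy-6-methyl-9-(2-methyl-1,3-dioxolan-2-yl)non-5-enoate | COC(=O)CC[C@H](O)/C=C(/C)[C@@H](O[Si](C)(C)C(C)(C)C)CCC1(C)OCCO1
F6 | step 9 | (5S)-5-[(1Z,3S)-3-(tert-butyldimethylsilyloxy)-2-methyl-5-(2-methyl-1,3-dioxolan-2-yl)pent-1-en-1-yl]dihydrofuran-2(3H)-one | O=C1CC[C@@H](/C=C(/C)[C@@H](O[Si](C)(C)C(C)(C)C)CCC2(C)OCCO2)O1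
F7 | step 9 | 3-(phenylselanyl) derivative of F6 (C3 configuration immaterial) | O=C1C([Se]c3ccccc3)C[C@@H](/C=C(/C)[C@@H](O[Si](C)(C)C(C)(C)C)CCC2(C)OCCO2)O1
F8 | step 11 | trans-4-vinyl-5-[(1Z,3S)-3-(tert-butyldimethylsilyloxy)-2-methyl-5-(2-methyl-1,3-dioxolan-2-yl)pent-1-en-1-yl]dihydrofuran-2(3H)-one (C6 and C7 as in 23) | O=C1C[C@H](C=C)[C@@H](/C=C(/C)[C@@H](O[Si](C)(C)C(C)(C)C)CCC2(C)OCCO2)O1
F9 | step 11 | trans-4-(2-hydroxyethyl) analogue of F8 | O=C1C[C@H](CCO)[C@@H](/C=C(/C)[C@@H](O[Si](C)(C)C(C)(C)C)CCC2(C)OCCO2)O1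
F10 | step 11 | 2-[(2S,3S)-2-[(1Z,3S)-3-(tert-butyldimethylsilyloxy)-2-methyl-5-(2-methyl-1,3-dioxolan-2-yl)pent-1-en-1-yl]-5-oxooxolan-3-yl]acetaldehyde | O=C1C[C@H](CC=O)[C@@H](/C=C(/C)[C@@H](O[Si](C)(C)C(C)(C)C)CCC2(C)OCCO2)O1
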